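The side chain O–C1'–C2'–C3'(=CH2)–C4'–C5'–C6'(OH)–C7'(CH3)2OH is cut at C4'–C5'. With C6' at the ketone level, the C3' methylidene lies γ,δ to that carbonyl, the signature of a Claisen rearrangement. A ketal Claisen reaction between a 2-substituted allylic alcohol, already tethered through O8 to the coumarin (benzene ring A, pyranone ring B), and the dimethyl ketal of 3-hydroxy-3-methylbutan-2-one therefore forges C4'–C5', creates the exocyclic C3'=CH2 and delivers the C6'-keto, C7'-hydroxy terminus in one operation. The precursor is the coumarin 8-O-ether of 3-(hydroxymethyl)but-3-en-1-ol. A catalyst-controlled reduction then sets (S)-C6'.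

Key step: step 4

Assumption: 8-hydroxy-7-methoxycoumarin is taken as purchasable, and the C6' carbinol of the target is (S) by CIP analysis of the given SMILES (O > C7' > C5' > H).

Step 1
Reactants: 1 8-hydroxy-7-methoxycoumarin; 2 3-bromobut-3-en-1-ol
Product: 3 8-[(3-bromobut-3-en-1-yl)oxy]-7-methoxycoumarin
Conditions: PPh3, diisopropyl azodicarboxylate, THF, 0 °C to rt
Reagents that add atoms: none
Why: Mitsunobu etherification, in which the acidic 8-phenol displaces the phosphonium-activated primary homoallylic alcohol under neutral conditions, so that base-induced elimination to a bromodiene is avoided and the lactone stays closed.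

Step 2
Reactants: 3 8-[(3-bromobut-3-en-1-yl)oxy]-7-methoxycoumarin; 4 (tributylstannyl)methanol
Product: 5 8-{[3-(hydroxymethyl)but-3-en-1-yl]oxy}-7-methoxycoumarin
Conditions: Pd(PPh3)4 (5 mol %), 1,4-dioxane, 95 °C, argon
Reagents that add atoms: none
Why: Stille cross-coupling (hydroxymethylation), in which zerovalent palladium inserts into the 2-bromoalkene C–Br bond, the oxygen-activated CH2OH group is transferred from tin in preference to butyl, and reductive elimination gives the 2-substituted allylic alcohol without any base or nucleophile that could open the lactone.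

Step 3
Reactants: 6 3-hydroxy-3-methylbutan-2-one
Product: 7 3,3-dimethoxy-2-methylbutan-2-ol
Conditions: HC(OMe)3, MeOH, p-toluenesulfonic acid monohydrate (cat.), rt; then Et3N, distillation
Reagents that add atoms: trimethyl orthoformate, COC(OC)OC; methanol, CO (solvent, exchanges methoxy groups with the orthoester)
Why: Acid-catalysed ketalisation of the ketone, driven to completion by the orthoester as dehydrating agent, while the tertiary alcohol is inert under these mild conditions.

Step 4
Reactants: 5 8-{[3-(hydroxymethyl)but-3-en-1-yl]oxy}-7-methoxycoumarin; 7 3,3-dimethoxy-2-methylbutan-2-ol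
Product: 10 8-[(7-hydroxy-7-methyl-3-methylidene-6-oxooctyl)oxy]-7-methoxycoumarin, via mixed methyl ketal 8 (not isolated), via allyl vinyl ether 9 (not isolated)
Conditions: 7 (5 equiv), 2,4-dinitrophenol (10 mol %), toluene, 110–120 °C, MeOH distilled off
Reagents that add atoms: none
Why: Acid-catalysed exchange of one methoxy group of 7 for the allylic hydroxyl of 5 gives mixed ketal 8, which loses methanol to the 2-alkoxy-1,5-diene 9; a chair-like [3,3]-sigmatropic shift then joins the enol ether CH2 (future C5') to the terminal alkene CH2 (future C4'), while the former O–CH2 carbon becomes the C3' methylidene and the ketal carbon becomes the C6' ketone. The closest known reaction type is the ketal Claisen rearrangement of allylic alcohols with this same hydroxy ketal, a relative of the Johnson orthoester and Saucy–Marbet variants. No ring is closed and no stereocentre is created, and because the new alkene is a terminal methylidene no E/Z question arises. The selectivity needed is regiochemical enol ether formation, which is secured because the ketal carbon has only one enolisable neighbour (its methyl group; C7' is quaternary), and the two CH2 termini of the 2-substituted allyl unit leave a single [3,3] pathway. Chemoselectivity rests on the weak acid and continuous removal of methanol, which should leave the coumarin lactone, the aryl alkyl ether, the tertiary alcohol and the position of the exocyclic double bond untouched.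

Step 5
Reactants: 10 8-[(7-hydroxy-7-methyl-3-methylidene-6-oxooctyl)oxy]-7-methoxycoumarin
Product: 11 7-methoxy-8-({7-methyl-3-methylidene-6-oxo-7-[(trimethylsilyl)oxy]octyl}oxy)coumarin
Conditions: N-(trimethylsilyl)imidazole (2 equiv), CH2Cl2, rt; filtration through Et3N-deactivated silica
Reagents that add atoms: N-(trimethylsilyl)imidazole, C[Si](C)(C)n1ccnc1
Why: Silyl transfer to the tertiary alcohol without enolising the ketone; capping the hydroxyl keeps it from consuming the borane and from delivering hydride outside catalyst control in step 6, and makes the C7' side clearly the large substituent.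

Step 6
Reactants: 11 7-methoxy-8-({7-methyl-3-methylidene-6-oxo-7-[(trimethylsilyl)oxy]octyl}oxy)coumarin
Product: 14 8-{[(6S)-6,7-dihydroxy-7-methyl-3-methylideneoctyl]oxy}-7-methoxycoumarin, via catechol borate ester 12 (not isolated), via silyl ether carbinol 13 (not isolated)
Conditions: (R)-Me-CBS oxazaborolidine [(3aR)-1-methyl-3,3-diphenyltetrahydro-1H,3H-pyrrolo[1,2-c][1,3,2]oxazaborole] (0.2 equiv), catecholborane (1.8 equiv), toluene, −78 to −40 °C; then MeOH, citric acid, rt
Reagents that add atoms: none
Why: Corey–Bakshi–Shibata reduction, in which the ketone binds the ring boron through the lone pair on the C5' methylene side, away from the bulky C7' silyloxy group, and nitrogen-bound catecholborane delivers hydride to the Re face of C6' to give the (S) carbinol; catecholborane at low temperature should neither hydroborate the methylidene nor reduce the coumarin, and methanolic citric acid then cleaves the borate and the trimethylsilyl ether.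

Compound list
1 | 8-hydroxy-7-methoxycoumarin (8-hydroxy-7-methoxy-2H-chromen-2-one) | COc1ccc2ccc(=O)oc2c1O | starting material
2 | 3-bromobut-3-en-1-ol | C=C(Br)CCO | starting material
3 | 8-[(3-bromobut-3-en-1-yl)oxy]-7-methoxycoumarin | C=C(Br)CCOc1c(OC)ccc2ccc(=O)oc12 | intermediate
4 | (tributylstannyl)methanol | OC[Sn](CCCC)(CCCC)CCCC | starting material
5 | 8-{[3-(hydroxymethyl)but-3-en-1-yl]oxy}-7-methoxycoumarin | C=C(CO)CCOc1c(OC)ccc2ccc(=O)oc12 | intermediate
6 | 3-hydroxy-3-methylbutan-2-one | CC(=O)C(C)(C)O | starting material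
7 | 3,3-dimethoxy-2-methylbutan-2-ol | COC(C)(OC)C(C)(C)O | intermediate
8 | 8-[(3-{[(3-hydroxy-2-methoxy-3-methylbutan-2-yl)oxy]methyl}but-3-en-1-yl)oxy]-7-methoxycoumarin (mixed methyl ketal, racemic at the ketal carbon) | C=C(CCOc1c(OC)ccc2ccc(=O)oc12)COC(C)(OC)C(C)(C)O | intermediate
9 | 8-[(3-{[(3-hydroxy-3-methylbut-1-en-2-yl)oxy]methyl}but-3-en-1-yl)oxy]-7-methoxycoumarin (allyl vinyl ether) | C=C(CCOc1c(OC)ccc2ccc(=O)oc12)COC(=C)C(C)(C)O | intermediate
10 | 8-[(7-hydroxy-7-methyl-3-methylidene-6-oxooctyl)oxy]-7-methoxycoumarin | C=C(CCOc1c(OC)ccc2ccc(=O)oc12)CCC(=O)C(C)(C)O | intermediate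
11 | 7-methoxy-8-({7-methyl-3-methylidene-6-oxo-7-[(trimethylsilyl)oxy]octyl}oxy)coumarin | C=C(CCOc1c(OC)ccc2ccc(=O)oc12)CCC(=O)C(C)(C)O[Si](C)(C)C | intermediate
12 | 8-({(6S)-6-[(1,3,2-benzodioxaborol-2-yl)oxy]-7-methyl-3-methylidene-7-[(trimethylsilyl)oxy]octyl}oxy)-7-methoxycoumarin | C=C(CCOc1c(OC)ccc2ccc(=O)oc12)CC[C@H](OB1Oc2ccccc2O1)C(C)(C)O[Si](C)(C)C | intermediate
13 | 8-({(6S)-6-hydroxy-7-methyl-3-methylidene-7-[(trimethylsilyl)oxy]octyl}oxy)-7-methoxycoumarin | C=C(CCOc1c(OC)ccc2ccc(=O)oc12)CC[C@H](O)C(C)(C)O[Si](C)(C)C | intermediate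
14 | 8-{[(6S)-6,7-dihydroxy-7-methyl-3-methylideneoctyl]oxy}-7-methoxycoumarin | C=C(CCOc1c(OC)ccc2ccc(=O)oc12)CC[C@H](O)C(C)(C)O | target

Total step count: 6. Longest linear sequence: 5 steps (steps 1, 2, 4, 5, 6 from compound 1); step 3 is a one-step side branch.

Steps most likely to fail

1. Step 4. The exchange and elimination equilibria may stall at the mixed ketal if methanol is not removed, and long heating with acid could move the exocyclic double bond into the chain or lead to simple acetal by-products. The fallback sets out from 5 and rejoins the route at 11, replacing the rearrangement by an enolate allylation. Appel bromination of 5 (CBr4, PPh3, CH2Cl2, 0 °C) should give 8-{[3-(bromomethyl)but-3-en-1-yl]oxy}-7-methoxycoumarin F1. In parallel, 6 is silylated with N-(trimethylsilyl)imidazole to 3-methyl-3-[(trimethylsilyl)oxy]butan-2-one F2, which can be deprotonated only at its methyl group (LiN(iPr)2, THF, −78 °C). Alkylation of this lithium enolate with F1 at −78 °C forms the same C4'–C5' bond; attack at either CH2 terminus of the 2-substituted allyl unit gives the same constitution. The product is 11, and step 6 follows.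

2. Step 2. Transfer of the sp3 hydroxymethyl group from tin is slow, so protodestannylation, butyl transfer or reduction of the vinyl bromide may compete. The fallback sets out from 1 and rejoins at 5, building the 2-substituted allylic alcohol by aldehyde α-methylenation instead of cross-coupling.
- O-Alkylation of 1 with 2-(3-chloropropyl)-1,3-dioxolane (K2CO3, KI cat., DMF, 80 °C) should give 8-[3-(1,3-dioxolan-2-yl)propoxy]-7-methoxycoumarin F3.
- Acetal hydrolysis (aqueous HCl, THF, rt) gives 4-[(7-methoxy-2-oxo-2H-chromen-8-yl)oxy]butanal F4.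
- Amine-catalysed α-methylenation with aqueous formaldehyde (pyrrolidine and propionic acid as catalysts, iPrOH, 45 °C) gives 4-[(7-methoxy-2-oxo-2H-chromen-8-yl)oxy]-2-methylidenebutanal F5.
- Luche 1,2-reduction (NaBH4, CeCl3·7H2O, MeOH, −20 °C) returns 5.

3. Step 6. Facial discrimination may be incomplete if uncatalysed reduction by catecholborane competes at the temperature the hindered ketone needs. The fallback sets out from 10 and ends at 14, replacing asymmetric catalysis by resolution.
- Reduction of 10 with NaBH4 (MeOH, 0 °C) should give racemic 8-[(6,7-dihydroxy-7-methyl-3-methylideneoctyl)oxy]-7-methoxycoumarin F6.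
- Esterification of the secondary hydroxyl only with (S)-2-methoxy-2-phenylacetic acid (dicyclohexylcarbodiimide, 4-(dimethylamino)pyridine, CH2Cl2) gives two diastereomers. These are the (6S)-carbinol (2S)-2-methoxy-2-phenylacetate F7 and the (6R)-carbinol (2S)-2-methoxy-2-phenylacetate F8, to be separated by chromatography or crystallisation and assigned by O-methylmandelate NMR shift analysis.
- Methanolysis of F7 (K2CO3, MeOH, rt, then mild acid to re-close any opened lactone) releases 14.

Further compounds
F1 | step 4 | 8-{[3-(bromomethyl)but-3-en-1-yl]oxy}-7-methoxycoumarin | C=C(CBr)CCOc1c(OC)ccc2ccc(=O)oc12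
F2 | step 4 | 3-methyl-3-[(trimethylsilyl)oxy]butan-2-one | CC(=O)C(C)(C)O[Si](C)(C)C
F3 | step 2 | 8-[3-(1,3-dioxolan-2-yl)propoxy]-7-methoxycoumarin | COc1ccc2ccc(=O)oc2c1OCCCC1OCCO1
F4 | step 2 | 4-[(7-methoxy-2-oxo-2H-chromen-8-yl)oxy]butanal | COc1ccc2ccc(=O)oc2c1OCCCC=O
F5 | step 2 | 4-[(7-methoxy-2-oxo-2H-chromen-8-yl)oxy]-2-methylidenebutanal | COc1ccc2ccc(=O)oc2c1OCCC(=C)C=O
F6 | step 6 | racemic 8-[(6,7-dihydroxy-7-methyl-3-methylideneoctyl)oxy]-7-methoxycoumarin | C=C(CCOc1c(OC)ccc2ccc(=O)oc12)CCC(O)C(C)(C)O
F7 | step 6 | (6S)-7-hydroxy-1-[(7-methoxy-2-oxo-2H-chromen-8-yl)oxy]-7-methyl-3-methylideneoctan-6-yl (2S)-2-methoxy-2-phenylacetate | C=C(CCOc1c(OC)ccc2ccc(=O)oc12)CC[C@H](OC(=O)[C@@H](OC)c1ccccc1)C(C)(C)O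
F8 | step 6 | (6R)-7-hydroxy-1-[(7-methoxy-2-oxo-2H-chromen-8-yl)oxy]-7-methyl-3-methylideneoctan-6-yl (2S)-2-methoxy-2-phenylacetate | C=C(CCOc1c(OC)ccc2ccc(=O)oc12)CC[C@@H](OC(=O)[C@@H](OC)c1ccccc1)C(C)(C)O
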